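Monday's 0.56 M of reagent against Saturday's 0.14 M gives twice the product at 40.0 h, not 4.00 times as much.

| flask | left-handed substrate | right-handed substrate | reagent | free catalyst | precatalyst | remark | time |
|---|---|---|---|---|---|---|---|
| Saturday's | 0.094 M | 0.094 M | 0.14 M | 15 mM | 0.94 mM | run made earlier |  |
| Monday's | 0.094 M | 0.094 M | 0.56 M | 15 mM | 0.94 mM | run made earlier |  |
| Sunday's | 0.094 M | 0.094 M | 0.282 M | 30 mM | 0.94 mM | run made earlier |  |
| flask | 0.094 M | 0.094 M | 0.282 M | 15 mM | 0.94 mM |  | 50 h |

- Saturday's (time / h: left-handed product / %, right-handed product / %): 3.00: 3.4, 3.2; 5.00: 5.4, 3.6; 8.00: 9.3, 5.5; 12.0: 11.6, 6.9; 15.0: 11.8, 7.5; 25.0: 15.4, 10.0; 40.0: 18.5, 11.2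
- Monday's (time / h: left-handed product / %, right-handed product / %): 6.00: 20.1, 12.2; 12.0: 25.0, 16.8; 15.0: 26.5, 17.0; 25.0: 32.5, 20.3; 30.0: 32.3, 21.6; 40.0: 34.6, 23.5
- Sunday's (time / h: left-handed product / %, right-handed product / %): 3.00: 11.6, 7.9; 6.00: 18.1, 12.2; 12.0: 25.3, 16.6; 20.0: 30.3, 20.0; 40.0: 35.8, 25.2

(standard deviation of a reading: 1 percentage point)

* left-handed product and right-handed product together, in percent of the left-handed substrate and right-handed substrate charged together, at 50 h
* excess of left-handed product over right-handed product in the product at 50 h
* whether the exchange between left-handed substrate and right-handed substrate keeps pace with the reaction: how far the product's excess at 50 h gets from its value without exchange to its value with instant exchange (above 80% keeps pace, below 20% hardly takes part, else lags behind)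

- free catalyst is single-handed; left-handed substrate and right-handed substrate are mirror images of each other, charged as a racemate, each of them at the stated concentration
- reactions considered so far: 2 free catalyst <-> resting dimer; reagent + free catalyst + right-handed substrate -> free catalyst + right-handed product; left-handed substrate + racemization catalyst <-> right-handed substrate + racemization catalyst; 2 reagent -> homo dimer; reagent + free catalyst + left-handed substrate -> free catalyst + left-handed product; precatalyst <-> racemization catalyst
- an excess is below zero if the other one leads

1. The first instants. The flask starts with reagent at 1.50 times the two substrates together. I watch the reagent: product is first order in it, homo dimer second order. At a given level of reagent and free catalyst, each substrate falls pseudo-first-order, exchange apart.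

2. The middle. In Saturday's run the first 3.00 h bring 6.60% of product. The stretch from 25.0 h to 40.0 h brings 4.3 percentage points. At 40.0 h the product holds 39.9% of Saturday's reagent, but 19.5% of Monday's.

3. The end. If the reagent goes mainly by its second-order loss, its integral over a long time grows with the logarithm of its charge. I call exposure the logarithm of one over the unreacted fraction of the substrates. At 40.0 h it reads 0.352 on Saturday and 0.870 on Monday. That makes the exposure step per doubling of the reagent charge 0.259.

4. The flask. Its catalyst matches those two runs, so I leave Sunday's 30 mM aside. Its reagent lies 1.01 doublings above Saturday's, which gives exposure 0.614 at 40.0 h. The mean gain of the two runs from 25.0 h to 40.0 h, scaled on logarithmic time, adds 0.0424. So I expect 48.1% at 50 h. The excess at 40.0 h reads 24.6% on Saturday and 19.1% on Monday, and I expect the flask between them.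

5. The forecast says 45% (41% to 49%), lower than mine, with excess 20% (17.5% to 22.5%) and exchange that lags behind. Its ground for the levelling yield is that “homodimerisation is eating the reagent”.

6. The flask gives 48.4% and excess 21.2%, and the exchange lags behind, 35% of the way.

    2 free catalyst ⇌ resting dimer, settled at all times (K = 18.0 M⁻¹)
    reagent + free catalyst + right-handed substrate → free catalyst + right-handed product (k = 0.00340 M⁻² s⁻¹)
    left-handed substrate + racemization catalyst ⇌ right-handed substrate + racemization catalyst, rate k3*[racemization catalyst]*[left-handed substrate] forward; the back reaction follows from the equilibrium constant (k = 0.00700 M⁻¹ s⁻¹)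
    2 reagent → homo dimer (k = 5.20 × 10⁻⁵ M⁻¹ s⁻¹)
    reagent + free catalyst + left-handed substrate → free catalyst + left-handed product (k = 0.00580 M⁻² s⁻¹)
    precatalyst ⇌ racemization catalyst (K = 4.10, k = 2.10 × 10⁻⁴ s⁻¹)

Just after the start of the flask, the loss to homo dimer uses reagent 5.0 times as fast as the making of left-handed product, half of that loss up to 50.0 h is done by 4.69 h, and 8.5% of the reagent is left at 50.0 h. From the flask's exposure of 0.662, the step of 0.259 per doubling reckons 69.0% for a neighbour charged with 1.1 M of reagent, and that neighbour gives 71.7%.

All runs are calculated with constants of no real substance; noise was put on by code.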